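**Assumption:** the target SMILES has no stereocentre and no stereogenic double bond, so it is achiral and needs no enantiocontrol; stereo-elements in intermediates (9, 10, 12–15) are transient and carried as racemates or mixtures.

## Retrosynthetic overview

1. Target 21 ⇐ phenol 16: the end-game only adjusts oxidation level and protecting groups (CH2CH2OSi → CH2CO2H, 2 × ArOMe → ArOH, CO2Me → CO2H).
2. Ring A of 16 is the only ring built (ring B is bought as 2',6'-dimethoxyacetophenone): 16 ⇐ dehydrogenation of cyclohexenone 15 ⇐ intramolecular aldol condensation (C3→C4) of triketone 13.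
3. 13 ⇐ intermolecular Michael addition (ring bond C1–C6) of diketone 3 to γ-oxo-enoate 11; the future acetyl of 3 is masked as a dioxolane so that only one carbon is doubly activated.
4. 3 ⇐ crossed Claisen condensation of acetophenone 1 with ester 2; 11 ⇐ methyl propiolate + 3-silyloxypropanal (alkynylation, trans-reduction, oxidation).

## Route

Step 1
Reactants: 1 2',6'-dimethoxyacetophenone; 2 ethyl 2-(2-methyl-1,3-dioxolan-2-yl)acetate (fructone)
Product: 3 1-(2,6-dimethoxyphenyl)-4-(2-methyl-1,3-dioxolan-2-yl)butane-1,3-dione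
Conditions: NaH (2.5 equiv), THF, 0 °C → reflux; AcOH quench (pH ≈ 5, ketal kept)
Reagents that add atoms: none
Why: Crossed Claisen condensation – the methyl-ketone enolate of 1 (carbonyl shielded by two ortho-OMe, so no self-aldol) acylates ester 2 and the product is trapped as its stable 1,3-diketonate.

Step 2
Reactants: 4 propane-1,3-diol
Product: 5 3-[(tert-butyldiphenylsilyl)oxy]propan-1-ol
Conditions: NaH (1.0 equiv), THF, rt; then TBDPSCl (1.0 equiv)
Reagents that add atoms: tert-butyl(chloro)diphenylsilane, CC(C)(C)[Si](Cl)(c1ccccc1)c1ccccc1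
Why: Monosilylation of a symmetrical diol through its sparingly soluble monosodium alkoxide, which reacts once.

Step 3
Reactants: 5 3-[(tert-butyldiphenylsilyl)oxy]propan-1-ol
Product: 6 3-[(tert-butyldiphenylsilyl)oxy]propanal
Conditions: Dess–Martin periodinane (1.2 equiv), CH2Cl2, 0 °C → rt
Reagents that add atoms: none
Why: Dess–Martin oxidation stops cleanly at the aldehyde and does not touch the silyl ether.

Step 4
Reactants: 7 methyl propiolate; 6 3-[(tert-butyldiphenylsilyl)oxy]propanal
Product: 9 methyl 6-[(tert-butyldiphenylsilyl)oxy]-4-hydroxyhex-2-ynoate (racemic), via lithium methyl propiolate 8 (not isolated)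
Conditions: LiHMDS (1.05 equiv), THF, −78 °C; then 6, −78 °C; AcOH quench
Reagents that add atoms: none
Why: Acetylide 1,2-addition (alkynylation) to the aldehyde at −78 °C; the new carbinol centre is racemic and is removed by oxidation in step 6.

Step 5
Reactants: 9 methyl 6-[(tert-butyldiphenylsilyl)oxy]-4-hydroxyhex-2-ynoate
Product: 10 methyl (2E)-6-[(tert-butyldiphenylsilyl)oxy]-4-hydroxyhex-2-enoate (racemic)
Conditions: Red-Al (1.5 equiv), THF, −72 °C; aqueous work-up
Reagents that add atoms: none
Why: Hydroxyl-directed trans-hydroalumination of the propargylic alcohol sets the E alkene by anti addition, and the conjugated ester survives at −72 °C.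

Step 6
Reactants: 10 methyl (2E)-6-[(tert-butyldiphenylsilyl)oxy]-4-hydroxyhex-2-enoate
Product: 11 methyl (2E)-6-[(tert-butyldiphenylsilyl)oxy]-4-oxohex-2-enoate
Conditions: Dess–Martin periodinane (1.2 equiv), CH2Cl2, 0 °C → rt
Reagents that add atoms: none
Why: Dess–Martin oxidation of the allylic alcohol gives the γ-oxo-enoate with the E geometry retained and the stereocentre erased.

Step 7
Reactants: 3 1-(2,6-dimethoxyphenyl)-4-(2-methyl-1,3-dioxolan-2-yl)butane-1,3-dione; 11 methyl (2E)-6-[(tert-butyldiphenylsilyl)oxy]-4-oxohex-2-enoate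
Product: 12 methyl 6-[(tert-butyldiphenylsilyl)oxy]-2-[1-(2,6-dimethoxyphenyl)-4-(2-methyl-1,3-dioxolan-2-yl)-1,3-dioxobutan-2-yl]-4-oxohexanoate (diastereomer mixture)
Conditions: Cs2CO3 (0.1 equiv), THF, 0 °C → rt
Reagents that add atoms: none
Why: Intermolecular Michael addition – the only doubly activated carbon of 3 adds to the enoate carbon β to the ketone (α to the ester), forming ring bond C1–C6; the two new stereocentres form unselectively and are erased on aromatisation.

Step 8
Reactants: 12 Michael adduct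
Product: 15 methyl 4-acetyl-5-{2-[(tert-butyldiphenylsilyl)oxy]ethyl}-2-(2,6-dimethoxybenzoyl)-3-oxocyclohex-4-ene-1-carboxylate (diastereomer and enol mixture), via free triketone 13 (not isolated), via cyclic aldol 14 (not isolated)
Conditions: TsOH·H2O (0.3 equiv), acetone–H2O 10:1, 45 °C; then Et3N (cat.), CH2Cl2, rt
Reagents that add atoms: water, O
Why: Ketal hydrolysis makes C3 a β-diketone carbon, and its intramolecular aldol condensation onto the saturated C4 ketone (Robinson-type ring closure) is the only six-ring closure that pairs the most acidic carbon with the most electrophilic carbonyl; the stereocentres are inconsequential.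

Step 9
Reactants: 15 cyclohexenone
Product: 16 methyl 4-acetyl-5-{2-[(tert-butyldiphenylsilyl)oxy]ethyl}-2-(2,6-dimethoxybenzoyl)-3-hydroxybenzoate
Conditions: DDQ (1.1 equiv), 1,4-dioxane, 80 °C
Reagents that add atoms: none
Why: DDQ dehydrogenation of the enolised dihydrophenol (cyclohexa-1,3-dienol tautomer) is driven by aromatisation and removes the remaining stereocentres.

Step 10
Reactants: 16 silyl ether
Product: 17 methyl 4-acetyl-2-(2,6-dimethoxybenzoyl)-3-hydroxy-5-(2-hydroxyethyl)benzoate
Conditions: HF·pyridine, THF, 0 °C → rt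
Reagents that add atoms: none
Why: Fluoride-driven desilylation (strong Si–F bond) under mildly acidic conditions that leave the esters, ketones and aryl ethers intact.

Step 11
Reactants: 17 primary alcohol
Product: 19 2-[2-acetyl-4-(2,6-dimethoxybenzoyl)-3-hydroxy-5-(methoxycarbonyl)phenyl]acetic acid, via arylacetaldehyde 18 (not isolated)
Conditions: Jones reagent (CrO3, aq. H2SO4), acetone, 0 °C
Reagents that add atoms: chromium trioxide (Jones reagent), O=[Cr](=O)=O; water, O
Why: Jones oxidation takes the primary alcohol through the aldehyde hydrate to the acid, while the hydrogen-bonded, electron-poor phenol and the acyl-deactivated rings resist Cr(VI).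

Step 12
Reactants: 19 bis-methyl ether
Product: 20 2-[2-acetyl-4-(2,6-dihydroxybenzoyl)-3-hydroxy-5-(methoxycarbonyl)phenyl]acetic acid
Conditions: BBr3 (8 equiv), CH2Cl2, −78 → 0 °C; H2O
Reagents that add atoms: none
Why: Lewis-acid ether cleavage – both methoxy groups are ortho to the ketone and are cleaved with chelation assistance at ≤ 0 °C, below the temperature at which cyclodehydration to a xanthone sets in.

Step 13
Reactants: 20 methyl ester
Product: 21 Huanglongmycin D, 4-acetyl-5-(carboxymethyl)-2-(2,6-dihydroxybenzoyl)-3-hydroxybenzoic acid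
Conditions: LiOH (8 equiv), THF–H2O 3:1, rt → 40 °C, Ar; then 1 M HCl to pH 2
Reagents that add atoms: lithium hydroxide, [Li+].[OH-]
Why: Saponification of the last ester; no leaving group remains on ring B, so base cannot cause xanthone closure, and any ester already cleaved in step 12 converges on the same product.

## Compound list

1 | 2',6'-dimethoxyacetophenone | CC(=O)c1c(OC)cccc1OC | starting material
2 | ethyl 2-(2-methyl-1,3-dioxolan-2-yl)acetate (fructone) | CCOC(=O)CC1(C)OCCO1 | starting material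
3 | 1-(2,6-dimethoxyphenyl)-4-(2-methyl-1,3-dioxolan-2-yl)butane-1,3-dione | COc1cccc(OC)c1C(=O)CC(=O)CC1(C)OCCO1 | intermediate
4 | propane-1,3-diol | OCCCO | starting material
5 | 3-[(tert-butyldiphenylsilyl)oxy]propan-1-ol | OCCCO[Si](c1ccccc1)(c1ccccc1)C(C)(C)C | intermediate
6 | 3-[(tert-butyldiphenylsilyl)oxy]propanal | O=CCCO[Si](c1ccccc1)(c1ccccc1)C(C)(C)C | intermediate
7 | methyl propiolate | C#CC(=O)OC | starting material
8 | lithium methyl propiolate | [Li]C#CC(=O)OC | intermediate (not isolated)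
9 | methyl 6-[(tert-butyldiphenylsilyl)oxy]-4-hydroxyhex-2-ynoate (racemic) | COC(=O)C#CC(O)CCO[Si](c1ccccc1)(c1ccccc1)C(C)(C)C | intermediate
10 | methyl (2E)-6-[(tert-butyldiphenylsilyl)oxy]-4-hydroxyhex-2-enoate (racemic) | COC(=O)/C=C/C(O)CCO[Si](c1ccccc1)(c1ccccc1)C(C)(C)C | intermediate
11 | methyl (2E)-6-[(tert-butyldiphenylsilyl)oxy]-4-oxohex-2-enoate | COC(=O)/C=C/C(=O)CCO[Si](c1ccccc1)(c1ccccc1)C(C)(C)C | intermediate
12 | methyl 6-[(tert-butyldiphenylsilyl)oxy]-2-[1-(2,6-dimethoxyphenyl)-4-(2-methyl-1,3-dioxolan-2-yl)-1,3-dioxobutan-2-yl]-4-oxohexanoate (diastereomer mixture) | COC(=O)C(CC(=O)CCO[Si](c1ccccc1)(c1ccccc1)C(C)(C)C)C(C(=O)c1c(OC)cccc1OC)C(=O)CC1(C)OCCO1 | intermediate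
13 | methyl 6-[(tert-butyldiphenylsilyl)oxy]-2-[1-(2,6-dimethoxyphenyl)-1,3,5-trioxohexan-2-yl]-4-oxohexanoate (diastereomer mixture) | COC(=O)C(CC(=O)CCO[Si](c1ccccc1)(c1ccccc1)C(C)(C)C)C(C(=O)c1c(OC)cccc1OC)C(=O)CC(C)=O | intermediate (not isolated)
14 | methyl 4-acetyl-5-{2-[(tert-butyldiphenylsilyl)oxy]ethyl}-2-(2,6-dimethoxybenzoyl)-5-hydroxy-3-oxocyclohexane-1-carboxylate (diastereomer mixture) | COC(=O)C1CC(O)(CCO[Si](c2ccccc2)(c2ccccc2)C(C)(C)C)C(C(C)=O)C(=O)C1C(=O)c1c(OC)cccc1OC | intermediate (not isolated)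
15 | methyl 4-acetyl-5-{2-[(tert-butyldiphenylsilyl)oxy]ethyl}-2-(2,6-dimethoxybenzoyl)-3-oxocyclohex-4-ene-1-carboxylate (diastereomer and enol mixture) | COC(=O)C1CC(CCO[Si](c2ccccc2)(c2ccccc2)C(C)(C)C)=C(C(C)=O)C(=O)C1C(=O)c1c(OC)cccc1OC | intermediate
16 | methyl 4-acetyl-5-{2-[(tert-butyldiphenylsilyl)oxy]ethyl}-2-(2,6-dimethoxybenzoyl)-3-hydroxybenzoate | COC(=O)c1cc(CCO[Si](c2ccccc2)(c2ccccc2)C(C)(C)C)c(C(C)=O)c(O)c1C(=O)c1c(OC)cccc1OC | intermediate
17 | methyl 4-acetyl-2-(2,6-dimethoxybenzoyl)-3-hydroxy-5-(2-hydroxyethyl)benzoate (may equilibrate with its cyclic hemiketal) | COC(=O)c1cc(CCO)c(C(C)=O)c(O)c1C(=O)c1c(OC)cccc1OC | intermediate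
18 | methyl 4-acetyl-2-(2,6-dimethoxybenzoyl)-3-hydroxy-5-(2-oxoethyl)benzoate | COC(=O)c1cc(CC=O)c(C(C)=O)c(O)c1C(=O)c1c(OC)cccc1OC | intermediate (not isolated)
19 | 2-[2-acetyl-4-(2,6-dimethoxybenzoyl)-3-hydroxy-5-(methoxycarbonyl)phenyl]acetic acid | COC(=O)c1cc(CC(=O)O)c(C(C)=O)c(O)c1C(=O)c1c(OC)cccc1OC | intermediate
20 | 2-[2-acetyl-4-(2,6-dihydroxybenzoyl)-3-hydroxy-5-(methoxycarbonyl)phenyl]acetic acid | COC(=O)c1cc(CC(=O)O)c(C(C)=O)c(O)c1C(=O)c1c(O)cccc1O | intermediate
21 | Huanglongmycin D, 4-acetyl-5-(carboxymethyl)-2-(2,6-dihydroxybenzoyl)-3-hydroxybenzoic acid (achiral) | CC(=O)c1c(CC(=O)O)cc(C(=O)O)c(C(=O)c2c(O)cccc2O)c1O | target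

## Summary

Total step count: 13.
Longest linear sequence: 12 steps (4 → 21, steps 2–13); step 1 is the convergent branch.

Three steps most likely to fail:

**Step 8 (unmasking and aldol ring closure).** The acid stage could divert the triketone to a 4-pyranone or cause retro-Claisen loss of an acyl group. The fallback sets out from 3 and comes back at 15. It unmasks before the C–C bond formation: hydrolysis of 3 (TsOH, acetone–H2O) gives 1-(2,6-dimethoxyphenyl)hexane-1,3,5-trione F3. F3 and enone 11 then undergo a one-pot base-mediated Michael/aldol condensation (Robinson annulation; cat. Cs2CO3, THF, then warming) to 15. The price is that F3 has two doubly activated carbons, so the regioisomer from Michael addition through C3 must be separated.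

**Step 7 (Michael addition of the hindered diketonate to enone 11).** The addition may be sluggish, reversible, or give some attack β to the ester. The fallback sets out from 9 (with 3) and comes back at 16. It raises the acceptor to the alkyne oxidation level: Dess–Martin oxidation of 9 gives methyl 6-[(tert-butyldiphenylsilyl)oxy]-4-oxohex-2-ynoate F1. Cs2CO3-catalysed Michael addition of 3 to this sterically undemanding ynone gives methyl 6-[(tert-butyldiphenylsilyl)oxy]-2-[1-(2,6-dimethoxyphenyl)-4-(2-methyl-1,3-dioxolan-2-yl)-1,3-dioxobutan-2-yl]-4-oxohex-2-enoate F2 (E/Z mixture). TsOH in acetone–H2O followed by Et3N then unmasks the acetyl, and the aldol condensation gives the aromatic ring directly, so steps 8 and 9 are skipped and no DDQ is needed.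

**Step 1 (Claisen condensation with the base-sensitive β-ketal ester).** Ester enolisation with E1cB opening of the dioxolane, or slow acylation, could lower the yield. The fallback sets out from 2 (with 1) and comes back at 3. It replaces the Claisen by an aldol–oxidation sequence: DIBAL-H reduction of 2 (toluene, −78 °C) gives 2-(2-methyl-1,3-dioxolan-2-yl)acetaldehyde F4. Aldol addition of the lithium enolate of 1 (LDA, THF, −78 °C) gives 1-(2,6-dimethoxyphenyl)-3-hydroxy-4-(2-methyl-1,3-dioxolan-2-yl)butan-1-one F5 (racemic). Dess–Martin oxidation of F5 gives 3.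

## Further compounds

F1 | step 7 | methyl 6-[(tert-butyldiphenylsilyl)oxy]-4-oxohex-2-ynoate | COC(=O)C#CC(=O)CCO[Si](c1ccccc1)(c1ccccc1)C(C)(C)C
F2 | step 7 | methyl 6-[(tert-butyldiphenylsilyl)oxy]-2-[1-(2,6-dimethoxyphenyl)-4-(2-methyl-1,3-dioxolan-2-yl)-1,3-dioxobutan-2-yl]-4-oxohex-2-enoate (E/Z mixture) | COC(=O)C(=CC(=O)CCO[Si](c1ccccc1)(c1ccccc1)C(C)(C)C)C(C(=O)c1c(OC)cccc1OC)C(=O)CC1(C)OCCO1
F3 | step 8 | 1-(2,6-dimethoxyphenyl)hexane-1,3,5-trione | COc1cccc(OC)c1C(=O)CC(=O)CC(C)=O
F4 | step 1 | 2-(2-methyl-1,3-dioxolan-2-yl)acetaldehyde | CC1(CC=O)OCCO1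
F5 | step 1 | 1-(2,6-dimethoxyphenyl)-3-hydroxy-4-(2-methyl-1,3-dioxolan-2-yl)butan-1-one (racemic) | COc1cccc(OC)c1C(=O)CC(O)CC1(C)OCCO1
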